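**Retrosynthetic overview**
- Last disconnection: the aryl–C(OH) bond. This gives a 2-methoxy-4-methylphenyl boron nucleophile and a symmetric ketone that already carries both isobutyrate arms (new Rh-catalysed 1,2-arylation).
- The ketone comes from 1,3-dihydroxyacetone and isobutyric anhydride by double O-acylation.
- The arylboronic acid comes from 2-bromo-5-methylanisole by Br–Li exchange and borylation. The purchased bromide fixes the 1,2,4-substitution pattern.
- No ring is formed, since the benzene ring is bought. The route has no protecting group, no redox step and no stereocentre to set.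

**Assumption 1:** the carbinol carbon carries two identical CH2OC(O)iPr arms, so the SMILES has no stereocentre. The target is achiral, and "single enantiomer" means this one compound.

**Assumption 2:** compound 1 is drawn as the monomer. Commercial solid that is partly the hemiketal dimer reverts to the monomer in pyridine.

**Step 1**
Reactants: 1 1,3-dihydroxyacetone; 2 isobutyric anhydride
Product: 3 2-oxopropane-1,3-diyl bis(2-methylpropanoate)
Conditions: 2 (2.4 equiv), pyridine/CH2Cl2 1:2, 0 °C → rt, 18 h; wash with 1 M HCl, then NaHCO3
Reagents that add atoms: none
Why: Pyridine-mediated O-acylation (nucleophilic acyl substitution) of the two primary hydroxyls is fast, the ketone offers no other site that is acylated under these mild conditions, and this is the standard way to make 1,3-diacyloxyacetones.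

**Step 2**
Reactants: 4 1-bromo-2-methoxy-4-methylbenzene (2-bromo-5-methylanisole)
Product: 7 (2-methoxy-4-methylphenyl)boronic acid, via aryllithium 5 (not isolated), via lithium aryltriisopropoxyborate 6 (not isolated)
Conditions: n-BuLi (1.05 equiv), THF, −78 °C, 30 min; B(OiPr)3 (1.3 equiv), −78 °C → rt; 1 M HCl, 0 °C, 15 min
Reagents that add atoms: triisopropyl borate, CC(C)OB(OC(C)C)OC(C)C; water, O
Why: Halogen–metal exchange followed by borylation works because Br–Li exchange is fast and regiospecific at −78 °C (the ortho-methoxy group stabilises 5), the hindered borate stops at ate complex 6, and brief mild acid hydrolysis frees the boronic acid.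

**Step 3**
Reactants: 3 2-oxopropane-1,3-diyl bis(2-methylpropanoate); 7 (2-methoxy-4-methylphenyl)boronic acid
Product: 8 2-hydroxy-2-(2-methoxy-4-methylphenyl)propane-1,3-diyl bis(2-methylpropanoate) (target)
Conditions: [Rh(OH)(cod)]2 (2.5 mol %), 7 (2.0 equiv in two portions), 1,4-dioxane/H2O 10:1, no added base, 50 °C, 16 h, Ar
Reagents that add atoms: none
Why: Proposed new method: base-free Rh(I)–diene-catalysed 1,2-addition of an arylboronic acid to a dihydroxyacetone diester, an acyclic, enolisable α,α'-bis(acyloxy) dialkyl ketone class on which, to my knowledge, no catalytic aryl–boron addition has been shown; Rh–OH transmetalates with 7 without external base to give an aryl–Rh(cod) species (a hemilabile o-OMe contact should slow its protonolysis), the carbonyl of 3, whose LUMO is lowered by two σ-withdrawing α-acyloxy groups and which is flanked only by CH2 groups, binds and inserts into the Rh–aryl bond through a four-centre transition state to form the aryl–C(quaternary) bond, and water should protonate the weakly basic tertiary Rh alkoxide faster than β-aryl elimination or acyl shift, releasing 8 and regenerating Rh–OH; the neutral medium leaves both hindered isobutyrates intact, and no stereocentre arises because the two arms are identical; closest known reaction type: Rh-catalysed (Miyaura-type) 1,2-addition of arylboronic acids to aldehydes and to activated ketones such as α-keto esters, isatins and trifluoromethyl ketones.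

**Compound list**
1 | 1,3-dihydroxyacetone (1,3-dihydroxypropan-2-one) | O=C(CO)CO | starting material
2 | isobutyric anhydride (2-methylpropanoic anhydride) | CC(C)C(=O)OC(=O)C(C)C | starting material
3 | 2-oxopropane-1,3-diyl bis(2-methylpropanoate) | CC(C)C(=O)OCC(=O)COC(=O)C(C)C | intermediate
4 | 1-bromo-2-methoxy-4-methylbenzene (2-bromo-5-methylanisole) | COc1cc(C)ccc1Br | starting material
5 | (2-methoxy-4-methylphenyl)lithium (not isolated) | [Li]c1ccc(C)cc1OC | intermediate
6 | lithium (2-methoxy-4-methylphenyl)triisopropoxyborate (not isolated) | [Li+].COc1cc(C)ccc1[B-](OC(C)C)(OC(C)C)OC(C)C | intermediate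
7 | (2-methoxy-4-methylphenyl)boronic acid | COc1cc(C)ccc1B(O)O | intermediate
8 | 2-hydroxy-2-(2-methoxy-4-methylphenyl)propane-1,3-diyl bis(2-methylpropanoate), achiral | COc1cc(C)ccc1C(O)(COC(=O)C(C)C)COC(=O)C(C)C | target

**Totals**
Total step count: 3 (convergent).
Longest linear sequence: 2 steps (1 → 3 → 8 or 4 → 7 → 8).

**Steps most likely to fail**

**Step 3 (the proposed new step).**
- Risk: protonolysis of the electron-rich, ortho-substituted aryl–Rh species, or enolisation of 3, may outrun carbonyl insertion. The result would be 3-methylanisole and recovered ketone.
- Fallback (known chemistry only): it sets out from bromide 4 and comes back at target 8. Aryllithium 5 is made from 4 as in step 2. It is added at −78 °C in THF to commercial 2,2-dimethyl-1,3-dioxan-5-one and quenched with water to give 5-(2-methoxy-4-methylphenyl)-2,2-dimethyl-1,3-dioxan-5-ol F1. The acetonide is cleaved with 80 % aqueous AcOH at 40 °C to 2-(2-methoxy-4-methylphenyl)propane-1,2,3-triol F2. Only the two primary hydroxyls are then acylated with anhydride 2 (2.1 equiv) in pyridine/CH2Cl2 at 0 °C without DMAP. The hindered tertiary benzylic hydroxyl stays free, and this gives 8.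

**Step 1.**
- Risk: slow cracking of dimeric 1, acylated hemiketal dimers, or an enol ester may contaminate 3.
- Fallback: it sets out from 1 and comes back at 3, and it masks the ketone first. Compound 1 is treated with trimethyl orthoformate and cat. TsOH in MeOH to give 2,2-dimethoxypropane-1,3-diol F3. This plain diol is acylated with 2 in pyridine to 2,2-dimethoxypropane-1,3-diyl bis(2-methylpropanoate) F4. The ketal is then hydrolysed with TFA/H2O in CH2Cl2 at rt to release 3.

**Step 2.**
- Risk: acid-promoted protodeboronation during work-up, butylation of 5 by the 1-bromobutane formed, or variable boroxine content of 7.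
- Fallback: it sets out from 4 and comes back at 7, and it replaces organolithium chemistry by Pd catalysis. Miyaura borylation of 4 uses bis(pinacolato)diboron, KOAc and Pd(dppf)Cl2 in dioxane at 90 °C. It gives 2-(2-methoxy-4-methylphenyl)-4,4,5,5-tetramethyl-1,3,2-dioxaborolane F5. The pinacol unit is then removed oxidatively with NaIO4/NH4OAc in acetone/H2O at rt to give 7.

**Further compounds**
F1 | step 3 | 5-(2-methoxy-4-methylphenyl)-2,2-dimethyl-1,3-dioxan-5-ol | COc1cc(C)ccc1C1(O)COC(C)(C)OC1
F2 | step 3 | 2-(2-methoxy-4-methylphenyl)propane-1,2,3-triol | COc1cc(C)ccc1C(O)(CO)CO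
F3 | step 1 | 2,2-dimethoxypropane-1,3-diol | COC(CO)(CO)OC
F4 | step 1 | 2,2-dimethoxypropane-1,3-diyl bis(2-methylpropanoate) | COC(COC(=O)C(C)C)(COC(=O)C(C)C)OC
F5 | step 2 | 2-(2-methoxy-4-methylphenyl)-4,4,5,5-tetramethyl-1,3,2-dioxaborolane | COc1cc(C)ccc1B1OC(C)(C)C(C)(C)O1
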